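**Early seconds.** You asked for a quick number and suspect that at the conversion in question the catalyst G sits mostly on E. I start from the first moments, because the answer hangs on how long each form of the catalyst lasts.

J 20 mM; Z 22.0 mM; G 1.0 mM; E 20 mM

    G + J ⇌ G.J (K1 = 74 L mol⁻¹, k1 = 410 L mol⁻¹ s⁻¹)
    G + E ⇌ G.E (K2 = 930 L mol⁻¹, k2 = 1800 L mol⁻¹ s⁻¹)
    Z + G.J → G + Q (k3 = 57 L mol⁻¹ s⁻¹)
    Z + G.E → G + D (k4 = 20 L mol⁻¹ s⁻¹)

- the form that holds most of the catalyst when 50% of the J and E together are converted (G / G.E / G.J)
- its share of the catalyst then
- apparent order in G when 50% of the J and E together are converted (percent change of the rate of making Q for one percent more G charged)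
- factor on the rate of making Q when 50% of the J and E together are converted if Z is charged twice over

**Counting lifetimes.** With the substrates as charged, a free G lasts 0.0226 s before it binds. With Z as charged, G.J falls back at 5.54 s⁻¹ and goes on at 1.3 s⁻¹, so it lasts 0.146 s. The rate of falling back over the rate of going on is then 4.42, and this is my fall-back number. For G.E the same number is 4.40. As Z is used, going on slows and the number rises. Because it stands above one, I treat both bound forms as near equilibrium with G, a pre-equilibrium.

**The split.** The catalyst then divides by binding weights: 19 for G.E, 1.5 for G.J and one for G. At the start G.E therefore holds 88.2%. Per unit present, E is consumed 4.41 times faster than J, the selectivity factor, so the share of G.E must fall. But G.E outweighs G.J while E stands above 0.0796 of J, since E binds more strongly. I commit to G.E as the resting state, with a share below that starting value, and my hand reckoning stops there.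

**The result.** The forecast gives G.E at 70%, an order in G of 1.3 and a factor of 8.5 for doubled Z, citing “E's much tighter binding”. The simulation reaches that conversion at 91.9 s with G.E at 69.8%, G at 14.7% and G.J at 15.5%; the order is 1.3 and the factor 8.38.

**Fall-back check.** At 16.1 s G.J in the flask falls back 6.3 times faster than it goes on, more than the 4.42 from Z as charged, which by my number puts Z at 70.2% of its charge. At that moment the step from Z + G.E to G + D takes Z 3.4 times faster than the step from Z + G.J to G + Q.

(The numbers were chosen freely; the result is computed.)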